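Ring B is cut at B1–B2 and B4–B5; ring B carries the ether oxygen at B1, H at B2, Br at B3, H at B4, Br at B5 and OH at B6, and ring A bears one methoxy group, four bromines and the ether oxygen. The contiguous triad B1(OAr)–B6(OH)–B5 is the C4–C3–C2 array of a 4-aryloxyacetoacetate. One Lewis-acid [3+3] cyclocondensation of its bis-silyl dienol ether with a malondialdehyde bis-acetal therefore builds ring B as a 3-aryloxysalicylate. The hindered diaryl ether is made beforehand by alkylation at sp3 carbon. The B5 carboxyl, ortho to the B6 hydroxyl, is finally exchanged for bromine by ipso bromodecarboxylation while B3 is brominated.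

Key step: step 5

Remark: the enol ether and diene geometries are drawn as single isomers for definiteness. Mixtures are acceptable, because every C=C geometry and both stereocentres of the open-chain intermediate are erased on aromatisation.

Step 1
Reactants: 1 guaiacol (2-methoxyphenol)
Product: 3 2,3,4,5-tetrabromo-6-methoxyphenol (tetrabromoguaiacol), via tribromoguaiacol 2 (not isolated)
Conditions: Br2 (3.1 equiv), CH2Cl2, 0 → 20 °C; then FeBr3 (0.05 equiv), Br2 (1.4 equiv), 40 °C; aq NaHSO3
Reagents that add atoms: bromine, BrBr
Why: Exhaustive electrophilic aromatic bromination, in which OH and OMe steer the first three bromines ortho and para to themselves (2) and FeBr3 catalysis should force the last, least activated position next to the methoxy group, as in the perhalogenation of guaiacol.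

Step 2
Reactants: 3 2,3,4,5-tetrabromo-6-methoxyphenol; 4 methyl 4-chloroacetoacetate (methyl 4-chloro-3-oxobutanoate)
Product: 6 methyl 3-oxo-4-(2,3,4,5-tetrabromo-6-methoxyphenoxy)butanoate, via potassium phenolate 5 (not isolated)
Conditions: K2CO3 (1.05 equiv), DMF, 20 °C, 30 min; then 4 (1.1 equiv) added slowly, 0 → 40 °C
Reagents that add atoms: none
Why: Williamson O-alkylation (SN2) at an alpha-chloro ketone, a strongly activated electrophile; the phenolate of this acidic perbrominated phenol is too weak a base to enolise the keto ester appreciably, and with every ring carbon substituted only oxygen can be alkylated.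

Step 3
Reactants: 6 methyl 3-oxo-4-(2,3,4,5-tetrabromo-6-methoxyphenoxy)butanoate
Product: 7 methyl (Z)-4-(2,3,4,5-tetrabromo-6-methoxyphenoxy)-3-(trimethylsilyloxy)but-2-enoate
Conditions: Me3SiCl (1.5 equiv), Et3N (1.6 equiv), toluene, 20 °C, 48 h; filtration under argon
Reagents that add atoms: chlorotrimethylsilane, C[Si](C)(C)Cl
Why: Soft enolisation and O-silylation of a beta-keto ester should give the ester-conjugated silyl enol ether (first stage of the standard two-stage preparation of 1,3-bis(silyloxy)dienes), leaving C4 untouched.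

Step 4
Reactants: 7 methyl (Z)-4-(2,3,4,5-tetrabromo-6-methoxyphenoxy)-3-(trimethylsilyloxy)but-2-enoate
Product: 9 (1Z,3Z)-1-methoxy-4-(2,3,4,5-tetrabromo-6-methoxyphenoxy)-1,3-bis(trimethylsilyloxy)buta-1,3-diene, via lithium dienolate 8 (not isolated)
Conditions: LDA (1.3 equiv, commercial solution free of alkyllithium), THF, −78 °C, 1 h; then Me3SiCl (1.5 equiv), −78 → 20 °C; used crude
Reagents that add atoms: chlorotrimethylsilane, C[Si](C)(C)Cl
Why: Kinetic gamma-deprotonation of the silyloxy enoate at C4 gives the extended dienolate 8, which the hard silyl chloride should trap on the ester oxygen; ring A carries no hydrogen and a lithium amide does not undergo bromine–lithium exchange, so the aryl bromides should survive.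

Step 5
Reactants: 9 (1Z,3Z)-1-methoxy-4-(2,3,4,5-tetrabromo-6-methoxyphenoxy)-1,3-bis(trimethylsilyloxy)buta-1,3-diene; 10 1,1,3,3-tetramethoxypropane
Product: 12 methyl 2-hydroxy-3-(2,3,4,5-tetrabromo-6-methoxyphenoxy)benzoate, via open-chain enol silane 11 (not isolated)
Conditions: 10 (1.2 equiv), Me3SiOTf (0.2 equiv), CH2Cl2, −78 → 20 °C, 20 h; then 10% aq HCl
Reagents that add atoms: none
Why: Me3SiOTf ionises one acetal of 10 to a methoxycarbenium ion, which is attacked by the terminal carbon of 9 (future B1), the vinylogous and most nucleophilic site, forming B1–B2 and giving enol silane 11 with release of Me3SiOMe and of the catalyst. After ionisation of the second acetal the enol silane carbon (future B5) attacks it and forms B4–B5, a 6-(enolendo)-exo-trig Mukaiyama aldol-type closure of ring B. Two beta-eliminations of methanol and enolisation on acidic work-up aromatise the ring to the hydrogen-bonded salicylate, so no stereocentre remains and none has to be controlled. The closest known reaction is the formal [3+3] cyclocondensation of 1,3-bis(silyloxy)buta-1,3-dienes, 4-aryloxy ones included, with 1,1,3,3-tetramethoxypropane under Me3SiOTf or TiCl4 promotion. The step needs the order terminal carbon first and central carbon second, which the vinylogous reactivity of the diene secures, and it needs no control of orientation because the three-carbon dielectrophile is symmetric. Ring A has no hydrogen, and its bromines and methyl ether should be inert to the silyl triflate at these temperatures.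

Step 6
Reactants: 12 methyl 2-hydroxy-3-(2,3,4,5-tetrabromo-6-methoxyphenoxy)benzoate
Product: 14 2-hydroxy-3-(2,3,4,5-tetrabromo-6-methoxyphenoxy)benzoic acid, via disodium salicylate 13 (not isolated)
Conditions: NaOH (4 equiv), THF/H2O, 50 °C; then aq HCl to pH 1
Reagents that add atoms: sodium hydroxide, [Na+].[OH-]
Why: Ester saponification by acyl substitution, slowed by the phenoxide and therefore run warm with excess base; the unactivated aryl bromides and aryl ethers of ring A should not undergo substitution by aqueous hydroxide at this temperature.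

Step 7
Reactants: 14 2-hydroxy-3-(2,3,4,5-tetrabromo-6-methoxyphenoxy)benzoic acid
Product: 16 2,4-dibromo-6-(2,3,4,5-tetrabromo-6-methoxyphenoxy)phenol, via 5-bromosalicylic acid 15 (not isolated)
Conditions: Br2 (2.1 equiv), AcOH/H2O (3:1), 20 → 50 °C; aq NaHSO3
Reagents that add atoms: bromine, BrBr
Why: The B6 hydroxyl directs the first bromine to B3 (para, electrophilic aromatic substitution) and the second to B5 by ipso attack, and the resulting cyclohexadienone carboxylic acid loses CO2 (bromodecarboxylation of salicylic acids in aqueous medium); B2 and B4 are meta to the hydroxyl and ring A is fully substituted, so exactly two bromines should enter.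

Compound list
1 | guaiacol (2-methoxyphenol) | COc1ccccc1O | starting material
2 | 2,3,4-tribromo-6-methoxyphenol (4,5,6-tribromoguaiacol), not isolated | COc1cc(Br)c(Br)c(Br)c1O | intermediate
3 | 2,3,4,5-tetrabromo-6-methoxyphenol | COc1c(O)c(Br)c(Br)c(Br)c1Br | intermediate
4 | methyl 4-chloroacetoacetate (methyl 4-chloro-3-oxobutanoate) | COC(=O)CC(=O)CCl | starting material
5 | potassium 2,3,4,5-tetrabromo-6-methoxyphenolate, not isolated | [K+].COc1c([O-])c(Br)c(Br)c(Br)c1Br | intermediate
6 | methyl 3-oxo-4-(2,3,4,5-tetrabromo-6-methoxyphenoxy)butanoate | COC(=O)CC(=O)COc1c(OC)c(Br)c(Br)c(Br)c1Br | intermediate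
7 | methyl (Z)-4-(2,3,4,5-tetrabromo-6-methoxyphenoxy)-3-(trimethylsilyloxy)but-2-enoate | COC(=O)/C=C(\O[Si](C)(C)C)COc1c(OC)c(Br)c(Br)c(Br)c1Br | intermediate
8 | lithium (1E,3Z)-1-methoxy-4-(2,3,4,5-tetrabromo-6-methoxyphenoxy)-3-(trimethylsilyloxy)buta-1,3-dien-1-olate, not isolated | [Li+].CO/C([O-])=C/C(O[Si](C)(C)C)=C/Oc1c(OC)c(Br)c(Br)c(Br)c1Br | intermediate
9 | (1Z,3Z)-1-methoxy-4-(2,3,4,5-tetrabromo-6-methoxyphenoxy)-1,3-bis(trimethylsilyloxy)buta-1,3-diene | CO/C(O[Si](C)(C)C)=C/C(O[Si](C)(C)C)=C/Oc1c(OC)c(Br)c(Br)c(Br)c1Br | intermediate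
10 | 1,1,3,3-tetramethoxypropane | COC(OC)CC(OC)OC | starting material
11 | methyl (Z)-5,7,7-trimethoxy-4-(2,3,4,5-tetrabromo-6-methoxyphenoxy)-3-(trimethylsilyloxy)hept-2-enoate, mixture of diastereomers at C4 and C5, not isolated | COC(=O)/C=C(\O[Si](C)(C)C)C(Oc1c(OC)c(Br)c(Br)c(Br)c1Br)C(OC)CC(OC)OC | intermediate
12 | methyl 2-hydroxy-3-(2,3,4,5-tetrabromo-6-methoxyphenoxy)benzoate | COC(=O)c1cccc(Oc2c(OC)c(Br)c(Br)c(Br)c2Br)c1O | intermediate
13 | disodium 2-oxido-3-(2,3,4,5-tetrabromo-6-methoxyphenoxy)benzoate, not isolated | [Na+].[Na+].[O-]C(=O)c1cccc(Oc2c(OC)c(Br)c(Br)c(Br)c2Br)c1[O-] | intermediate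
14 | 2-hydroxy-3-(2,3,4,5-tetrabromo-6-methoxyphenoxy)benzoic acid | OC(=O)c1cccc(Oc2c(OC)c(Br)c(Br)c(Br)c2Br)c1O | intermediate
15 | 5-bromo-2-hydroxy-3-(2,3,4,5-tetrabromo-6-methoxyphenoxy)benzoic acid, not isolated | OC(=O)c1cc(Br)cc(Oc2c(OC)c(Br)c(Br)c(Br)c2Br)c1O | intermediate
16 | 2,4-dibromo-6-(2,3,4,5-tetrabromo-6-methoxyphenoxy)phenol | COc1c(Br)c(Br)c(Br)c(Br)c1Oc1cc(Br)cc(Br)c1O | target

Total step count: 7. Longest linear sequence: 7 steps (1 to 16).

Steps most likely to fail

Step 5. The diene may be protodesilylated back to the keto ester before it finds the carbenium ion, or the sequence may stall after the first C–C bond so that the open-chain enol silane is hydrolysed instead of closing. The fallback sets out from 3 and comes back at 12; ring B is then taken from a ready-made benzoate instead of being built. The phenolate of 3 would displace fluoride from methyl 3-fluoro-2-nitrobenzoate (K2CO3, DMF, 90 °C; nucleophilic aromatic substitution activated by the ortho nitro group) to give methyl 2-nitro-3-(2,3,4,5-tetrabromo-6-methoxyphenoxy)benzoate F1. Reduction with Fe powder and NH4Cl in aqueous ethanol, which spares aryl bromides, should give methyl 2-amino-3-(2,3,4,5-tetrabromo-6-methoxyphenoxy)benzoate F2. Diazotisation (NaNO2, aq H2SO4, 0 °C) to 2-(methoxycarbonyl)-6-(2,3,4,5-tetrabromo-6-methoxyphenoxy)benzenediazonium hydrogen sulfate F3, followed by hydrolysis in hot dilute H2SO4, would deliver 12, and the route continues with step 6. Ring A has no free position, so the diazonium ion cannot cyclise onto it.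

Step 2. Base-induced self-condensation or C-alkylation of the chloro keto ester may outrun O-alkylation by the hindered, weakly nucleophilic phenolate. The fallback sets out from 3 and comes back at 6; it uses a masked keto ester that has no acidic methylene. Phenol 3 would be alkylated with methyl (E)-4-bromo-3-methoxybut-2-enoate (K2CO3, acetone, reflux; SN2 at an allylic bromide) to give methyl (E)-3-methoxy-4-(2,3,4,5-tetrabromo-6-methoxyphenoxy)but-2-enoate F4. Hydrolysis of the enol ether (2 M aq HCl, THF, 40 °C) should then release keto ester 6.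

Step 7. Decarboxylation may stall after the first bromination if the lipophilic acid is poorly ionised in the medium, or excess bromine may attack the product further. The fallback sets out from 14 and comes back at 16; it separates loss of the carboxyl from bromination. Protodecarboxylation of 14 (Ag2CO3 0.1 equiv, AcOH cat., DMSO, 120 °C) should give 2-(2,3,4,5-tetrabromo-6-methoxyphenoxy)phenol F5. Ordinary electrophilic bromination (Br2 2.0 equiv, AcOH, 20 °C) would then enter para and at the one free ortho position of the hydroxyl to give 16.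

Further compounds
F1 | step 5 | methyl 2-nitro-3-(2,3,4,5-tetrabromo-6-methoxyphenoxy)benzoate | COC(=O)c1cccc(Oc2c(OC)c(Br)c(Br)c(Br)c2Br)c1[N+](=O)[O-]
F2 | step 5 | methyl 2-amino-3-(2,3,4,5-tetrabromo-6-methoxyphenoxy)benzoate | COC(=O)c1cccc(Oc2c(OC)c(Br)c(Br)c(Br)c2Br)c1N
F3 | step 5 | 2-(methoxycarbonyl)-6-(2,3,4,5-tetrabromo-6-methoxyphenoxy)benzenediazonium hydrogen sulfate | COC(=O)c1cccc(Oc2c(OC)c(Br)c(Br)c(Br)c2Br)c1[N+]#N.OS(=O)(=O)[O-]
F4 | step 2 | methyl (E)-3-methoxy-4-(2,3,4,5-tetrabromo-6-methoxyphenoxy)but-2-enoate | CO/C(COc1c(OC)c(Br)c(Br)c(Br)c1Br)=C/C(=O)OC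
F5 | step 7 | 2-(2,3,4,5-tetrabromo-6-methoxyphenoxy)phenol | COc1c(Br)c(Br)c(Br)c(Br)c1Oc1ccccc1O
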